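**Plan**
- Retrosynthesis: cut first the bond between the C6 methylene and C4 of a guaiacol ring, then the two ring-B bonds C4a–C5 and C8–C8a (Diels–Alder), then the central diene bond (alkenyl–alkenyl Suzuki coupling), then the aryl–alkyne bond.
- Forward: aryl iodide → arylpropyne → alkenylboronate → 1-aryl-2-methyl-3-(hydroxymethyl)butadiene. Ring B is then closed onto a ready-made methoxyquinone ring, guaiacol is joined, and desilylation ends the route.
- Helper groups: the bromine of 2-bromo-6-methoxybenzoquinone steers the regiochemistry and, leaving as HBr, sets the oxidation level; a TIPS ether masks the C8-aryl phenol until the last step.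
- Enabling feature: the C6 methylene is tied to the oxygen on C4 through C6=C5 and C4a=C4 (a vinylogous para relationship, 1,7 across the naphthalene). At the hydroquinone level a C6–CH2OH therefore ionises to an extended quinone methide, and the 5,8-dihydro ring B delivered by the cycloaddition is an isomer of exactly that hydroquinone.
- Stereochemistry: the target has no stereocentre. Diene geometry comes from syn-borylcupration and stereoretentive coupling; the sp3 centres of the dihydro intermediates are racemic and are erased on aromatisation.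

Key step: step 7

Assumption: the C8–aryl axis carries no ortho substituent on the guaiacyl ring and is taken as freely rotating, so no atropisomerism needs control; 1, 3 (as a THF solution), 6, 8 and 12 are taken as commercial.

**Step 1**
Reactants: 1 4-iodo-2-methoxyphenol
Product: 2 (4-iodo-2-methoxyphenoxy)triisopropylsilane
Conditions: TIPSCl, imidazole, DMF, rt
Reagents that add atoms: chlorotriisopropylsilane, CC(C)[Si](Cl)(C(C)C)C(C)C
Why: Imidazole-promoted O-silylation of a phenol should give a bulky aryl silyl ether that tolerates the later basic couplings and the acidic key step.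

**Step 2**
Reactants: 2 (4-iodo-2-methoxyphenoxy)triisopropylsilane; 3 propyne
Product: 4 [2-methoxy-4-(prop-1-yn-1-yl)phenoxy]triisopropylsilane
Conditions: PdCl2(PPh3)2 (2 mol %), CuI (4 mol %), propyne (1 M in THF), Et3N, rt, sealed vessel
Reagents that add atoms: none
Why: Sonogashira coupling of an aryl iodide with a terminal alkyne should proceed at room temperature and leave the silyl ether untouched.

**Step 3**
Reactants: 4 [2-methoxy-4-(prop-1-yn-1-yl)phenoxy]triisopropylsilane
Product: 5 2-{(Z)-1-[3-methoxy-4-(triisopropylsilyloxy)phenyl]prop-1-en-2-yl}-4,4,5,5-tetramethyl-1,3,2-dioxaborolane (aryl and methyl cis; aryl trans to boron)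
Conditions: B2pin2, CuCl (5 mol %), Xantphos (5 mol %), NaOtBu (10 mol %), MeOH (2 equiv), THF, rt
Reagents that add atoms: bis(pinacolato)diboron, CC1(C)OB(OC1(C)C)B1OC(C)(C)C(C)(C)O1
Why: Copper-catalysed formal hydroboration (syn-borylcupration, then protonolysis by MeOH with retention) of an aryl alkyl alkyne should place copper on the aryl-bearing carbon and boron on the methyl-bearing carbon, which fixes the alkene geometry.

**Step 4**
Reactants: 5 the (Z)-alkenylboronate; 6 2-bromoprop-2-en-1-ol
Product: 7 (3E)-4-[3-methoxy-4-(triisopropylsilyloxy)phenyl]-3-methyl-2-methylidenebut-3-en-1-ol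
Conditions: PdCl2(dppf) (5 mol %), K3PO4, THF/H2O, 60 °C
Reagents that add atoms: none
Why: Suzuki–Miyaura coupling of an alkenylboronate with a vinyl bromide is stereoretentive, so the aryl group should end up trans to the new diene carbon (the E-diene that can reach the s-cis form), with the free hydroxymethyl group carried along.

**Step 5**
Reactants: 8 2-bromo-6-methoxyphenol
Product: 9 2-bromo-6-methoxycyclohexa-2,5-diene-1,4-dione (2-bromo-6-methoxy-1,4-benzoquinone)
Conditions: Fremy's salt (2.2 equiv), KH2PO4 buffer, acetone/H2O, 0 °C to rt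
Reagents that add atoms: potassium nitrosodisulfonate (Fremy's salt), [K+].[K+].[O]N(S(=O)(=O)[O-])S(=O)(=O)[O-]
Why: Teuber oxidation of a 2,6-disubstituted phenol with a free para position should give the para-quinone selectively.

**Step 6**
Reactants: 7 the dienol; 9 2-bromo-6-methoxy-1,4-benzoquinone
Product: 11 6-(hydroxymethyl)-2-methoxy-8-[3-methoxy-4-(triisopropylsilyloxy)phenyl]-7-methyl-5,8-dihydronaphthalene-1,4-dione (racemic), via bromo cycloadduct 10 (not isolated)
Conditions: PhMe, 50 °C, Ar, dark; then Et3N (1.05 equiv), 0 °C, 10 min; cold 1 M HCl wash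
Reagents that add atoms: none
Why: Diels–Alder reaction at the brominated double bond (the methoxy-bearing one is deactivated) should join the unsubstituted diene terminus to the bromine-free carbon β to the C1 carbonyl and the aryl-bearing terminus to the C–Br carbon (endo approach gives the cis-fused adduct 10), and E1cB loss of HBr through the C4a enolate then gives the 5,8-dihydroquinone with the aryl group peri to the carbonyl that neighbours the methoxy group.

**Step 7**
Reactants: 11 the 5,8-dihydroquinone alcohol; 12 guaiacol (2-methoxyphenol)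
Product: 16 6-(4-hydroxy-3-methoxybenzyl)-2-methoxy-8-[3-methoxy-4-(triisopropylsilyloxy)phenyl]-7-methylnaphthalene-1,4-dione, via naphthalene-1,4-diol 13 (not isolated), via extended quinone methide 14 (not isolated), via arylated hydroquinone 15 (not isolated)
Conditions: guaiacol (10 equiv), TsOH·H2O (20 mol %), HFIP, Ar, 0 °C to 40 °C; then air, EtOAc/aq NaHCO3, rt
Reagents that add atoms: none
Why: Proposed new method: acid-catalysed double enolisation of 11 (loss of H8 and H5) aromatises ring B and delivers, with no external reductant, the naphthalene-1,4-diol 13, in which the oxygen on C4 can push through C4=C4a and C5=C6 to expel water from the C6 hydroxymethyl group; this gives the extended quinone methide 14 (present as its O-protonated benzylic cation), which guaiacol captures in a Friedel–Crafts sense to give 15, and air then returns the quinone. The closest known reaction types are the acid-mediated dehydrative Friedel–Crafts benzylation of phenols by p-hydroxybenzyl alcohols through p-quinone methides and the reductive activation of quinones that carry a benzylic leaving group; new here are the dihydro ring as built-in reductant and the relay through a 1,7-naphthoquinone methide. No ring is closed and no stereocentre is formed; the C8 stereocentre of 11 is erased when ring B becomes aromatic. Site selectivity on the electrophile is secured because both cationic manifolds (allyl cation at the dihydro stage, benzylic cation at the naphthalene stage) offer the unhindered CH2 terminus, the other allyl terminus C7 being tertiary and flanked by the C8 aryl group. Selectivity on guaiacol for C4, para to the free hydroxyl, rests on that position being the most activated and least hindered one. Capture by the arene rather than proton capture at CH2 or self-alkylation at C3 of 13 is favoured by the large excess of guaiacol and by the acidic, weakly nucleophilic medium that keeps 14 protonated.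

**Step 8**
Reactants: 16 the mono-TIPS ether of the target
Product: 17 larreantin, 6-(4-hydroxy-3-methoxybenzyl)-8-(4-hydroxy-3-methoxyphenyl)-2-methoxy-7-methylnaphthalene-1,4-dione
Conditions: TBAF (1.2 equiv), AcOH (1.5 equiv), THF, 0 °C
Reagents that add atoms: none
Why: Fluoride-mediated cleavage of the aryl silyl ether, buffered with acetic acid, should free the second phenol without harming the base-sensitive methoxyquinone.

**Compound list**
1 | 4-iodo-2-methoxyphenol | COc1cc(I)ccc1O | starting material
2 | (4-iodo-2-methoxyphenoxy)triisopropylsilane | COc1cc(I)ccc1O[Si](C(C)C)(C(C)C)C(C)C | intermediate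
3 | propyne | CC#C | starting material
4 | [2-methoxy-4-(prop-1-yn-1-yl)phenoxy]triisopropylsilane | CC#Cc1ccc(O[Si](C(C)C)(C(C)C)C(C)C)c(OC)c1 | intermediate
5 | 2-{(Z)-1-[3-methoxy-4-(triisopropylsilyloxy)phenyl]prop-1-en-2-yl}-4,4,5,5-tetramethyl-1,3,2-dioxaborolane | C/C(B1OC(C)(C)C(C)(C)O1)=C\c1ccc(O[Si](C(C)C)(C(C)C)C(C)C)c(OC)c1 | intermediate
6 | 2-bromoprop-2-en-1-ol | OCC(Br)=C | starting material
7 | (3E)-4-[3-methoxy-4-(triisopropylsilyloxy)phenyl]-3-methyl-2-methylidenebut-3-en-1-ol | C=C(CO)/C(C)=C/c1ccc(O[Si](C(C)C)(C(C)C)C(C)C)c(OC)c1 | intermediate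
8 | 2-bromo-6-methoxyphenol | COc1cccc(Br)c1O | starting material
9 | 2-bromo-6-methoxy-1,4-benzoquinone | COC1=CC(=O)C=C(Br)C1=O | intermediate
10 | 8a-bromo-6-(hydroxymethyl)-2-methoxy-8-[3-methoxy-4-(triisopropylsilyloxy)phenyl]-7-methyl-4a,5,8,8a-tetrahydronaphthalene-1,4-dione; cis-fused, H-4a and Br cis, aryl trans to Br, racemic (one enantiomer drawn) | COC1=CC(=O)[C@H]2CC(CO)=C(C)[C@@H](c3ccc(O[Si](C(C)C)(C(C)C)C(C)C)c(OC)c3)[C@@]2(Br)C1=O | intermediate (not isolated)
11 | 6-(hydroxymethyl)-2-methoxy-8-[3-methoxy-4-(triisopropylsilyloxy)phenyl]-7-methyl-5,8-dihydronaphthalene-1,4-dione; racemic at C8 | COC1=CC(=O)C2=C(C1=O)C(c3ccc(O[Si](C(C)C)(C(C)C)C(C)C)c(OC)c3)C(C)=C(CO)C2 | intermediate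
12 | guaiacol (2-methoxyphenol) | COc1ccccc1O | starting material
13 | 6-(hydroxymethyl)-2-methoxy-8-[3-methoxy-4-(triisopropylsilyloxy)phenyl]-7-methylnaphthalene-1,4-diol | COc1cc(O)c2cc(CO)c(C)c(-c3ccc(O[Si](C(C)C)(C(C)C)C(C)C)c(OC)c3)c2c1O | intermediate (not isolated)
14 | extended quinone methide: 4-hydroxy-3-methoxy-5-[3-methoxy-4-(triisopropylsilyloxy)phenyl]-6-methyl-7-methylidenenaphthalen-1(7H)-one (C6=CH2 and C4=O in target numbering) | COC1=CC(=O)C2=CC(=C)C(C)=C(c3ccc(O[Si](C(C)C)(C(C)C)C(C)C)c(OC)c3)C2=C1O | intermediate (not isolated)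
15 | 6-(4-hydroxy-3-methoxybenzyl)-2-methoxy-8-[3-methoxy-4-(triisopropylsilyloxy)phenyl]-7-methylnaphthalene-1,4-diol | COc1cc(O)c2cc(Cc3ccc(O)c(OC)c3)c(C)c(-c3ccc(O[Si](C(C)C)(C(C)C)C(C)C)c(OC)c3)c2c1O | intermediate (not isolated)
16 | 6-(4-hydroxy-3-methoxybenzyl)-2-methoxy-8-[3-methoxy-4-(triisopropylsilyloxy)phenyl]-7-methylnaphthalene-1,4-dione | COC1=CC(=O)c2cc(Cc3ccc(O)c(OC)c3)c(C)c(-c3ccc(O[Si](C(C)C)(C(C)C)C(C)C)c(OC)c3)c2C1=O | intermediate
17 | larreantin | COC1=CC(=O)c2cc(Cc3ccc(O)c(OC)c3)c(C)c(-c3ccc(O)c(OC)c3)c2C1=O | target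

**Step count and risks**
Total steps: 8. Longest linear sequence: 7 (steps 1, 2, 3, 4, 6, 7, 8).

Steps most likely to fail:

1. Step 7 (Proposed new method). What may go wrong: proton capture at the methylene of the quinone methide, which is an internal redox to the 6,7-dimethylquinone; attack of guaiacol through positions other than C4; self-alkylation through C3 of the naphthalenediol; and redox scrambling between dihydroquinone and naphthalenediol species that drains only slowly towards the aromatic hydroquinone. Fallback with known chemistry, setting out from 11 and from 2 and returning at 17: stirring 11 with Et3N in THF under air should isomerise and oxidise it to the quinone alcohol F1, and PBr3 in CH2Cl2 at 0 °C should convert this to the benzylic bromide F2. Separately, Miyaura borylation of 2 (B2pin2, PdCl2(dppf), KOAc, dioxane, 80 °C) should give the arylboronate F3. A benzylic sp3–sp2 Suzuki–Miyaura coupling of F2 with F3 (PdCl2(dppf), K2CO3, THF/H2O, 60 °C) fixes the attachment site on the guaiacyl ring by the boron position and should give the bis-silyl ether F4, which TBAF/AcOH desilylates at both phenols to 17.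

2. Step 6. What may go wrong: slow cycloaddition at the bromine-bearing carbon against the aryl-substituted diene terminus; HBr-induced ionisation of the allylic alcohol before the base is added; and overshoot of the base treatment (isomerisation followed by air oxidation), which would shift the oxidation level away from that needed in step 7. Fallback, setting out from 7 and returning at 11: thermal Diels–Alder reaction of 7 with commercial 2-methoxy-1,4-benzoquinone (PhMe, 80 °C) should give the bromine-free cis adduct F5, the regiochemistry now resting on the methoxy group alone (the C4 carbonyl is deactivated as a vinylogous ester, so the C1 carbonyl directs). Enolisation (catalytic Et3N, Ar) should give the 5,8-dihydronaphthalene-1,4-diol F6, and oxidation limited to the hydroquinone ring with Ag2O (Et2O, Na2SO4, rt) should give 11.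

3. Step 4. What may go wrong: slow transmetalation of the hindered α-methyl alkenylboronate, protodeboronation, and β-hydroxide elimination from the 2-palladated allyl alcohol. Fallback, setting out from 4 and returning at 7, building the diene by carbonyl olefination instead of cross-coupling: nickel-catalysed reductive coupling of 4 with (tert-butyldimethylsilyloxy)acetaldehyde (Ni(cod)2, PBu3, Et3B) should form the C–C bond at the methyl-bearing alkyne carbon by syn addition and give the (E)-allylic alcohol F7. Dess–Martin oxidation should give the enone F8, Wittig methylenation (Ph3P=CH2, THF) the diene silyl ether F9, and CSA in MeOH at 0 °C should remove the primary TBS group in the presence of the aryl TIPS ether to give 7.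

**Further compounds**
F1 | step 7 | 6-(hydroxymethyl)-2-methoxy-8-[3-methoxy-4-(triisopropylsilyloxy)phenyl]-7-methylnaphthalene-1,4-dione | COC1=CC(=O)c2cc(CO)c(C)c(-c3ccc(O[Si](C(C)C)(C(C)C)C(C)C)c(OC)c3)c2C1=O
F2 | step 7 | 6-(bromomethyl)-2-methoxy-8-[3-methoxy-4-(triisopropylsilyloxy)phenyl]-7-methylnaphthalene-1,4-dione | COC1=CC(=O)c2cc(CBr)c(C)c(-c3ccc(O[Si](C(C)C)(C(C)C)C(C)C)c(OC)c3)c2C1=O
F3 | step 7 | 2-[3-methoxy-4-(triisopropylsilyloxy)phenyl]-4,4,5,5-tetramethyl-1,3,2-dioxaborolane | COc1cc(B2OC(C)(C)C(C)(C)O2)ccc1O[Si](C(C)C)(C(C)C)C(C)C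
F4 | step 7 | 2-methoxy-6-[3-methoxy-4-(triisopropylsilyloxy)benzyl]-8-[3-methoxy-4-(triisopropylsilyloxy)phenyl]-7-methylnaphthalene-1,4-dione | COC1=CC(=O)c2cc(Cc3ccc(O[Si](C(C)C)(C(C)C)C(C)C)c(OC)c3)c(C)c(-c3ccc(O[Si](C(C)C)(C(C)C)C(C)C)c(OC)c3)c2C1=O
F5 | step 6 | 6-(hydroxymethyl)-2-methoxy-8-[3-methoxy-4-(triisopropylsilyloxy)phenyl]-7-methyl-4a,5,8,8a-tetrahydronaphthalene-1,4-dione; cis-fused, H-4a, H-8a and H-8 cis, racemic (one enantiomer drawn) | COC1=CC(=O)[C@H]2CC(CO)=C(C)[C@@H](c3ccc(O[Si](C(C)C)(C(C)C)C(C)C)c(OC)c3)[C@H]2C1=O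
F6 | step 6 | 6-(hydroxymethyl)-2-methoxy-8-[3-methoxy-4-(triisopropylsilyloxy)phenyl]-7-methyl-5,8-dihydronaphthalene-1,4-diol; racemic | COc1cc(O)c2c(c1O)C(c1ccc(O[Si](C(C)C)(C(C)C)C(C)C)c(OC)c1)C(C)=C(CO)C2
F7 | step 4 | (3E)-1-(tert-butyldimethylsilyloxy)-4-[3-methoxy-4-(triisopropylsilyloxy)phenyl]-3-methylbut-3-en-2-ol; racemic | C/C(=C\c1ccc(O[Si](C(C)C)(C(C)C)C(C)C)c(OC)c1)C(O)CO[Si](C)(C)C(C)(C)C
F8 | step 4 | (3E)-1-(tert-butyldimethylsilyloxy)-4-[3-methoxy-4-(triisopropylsilyloxy)phenyl]-3-methylbut-3-en-2-one | C/C(=C\c1ccc(O[Si](C(C)C)(C(C)C)C(C)C)c(OC)c1)C(=O)CO[Si](C)(C)C(C)(C)C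
F9 | step 4 | tert-butyl{(3E)-4-[3-methoxy-4-(triisopropylsilyloxy)phenyl]-3-methyl-2-methylidenebut-3-enyloxy}dimethylsilane | C=C(CO[Si](C)(C)C(C)(C)C)/C(C)=C/c1ccc(O[Si](C(C)C)(C(C)C)C(C)C)c(OC)c1
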